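**Retrosynthetic overview**

1. The strategy rests on ring F, the dimethoxybenzo ring: it carries the ether oxygen bound to C-8 and the ketone carbon on adjacent carbons, with a methoxy group beside the acyl-bearing carbon and H beside the oxygen-bearing carbon. This is the pattern of 3,5-dimethoxybenzyne inserted between a tertiary C-8 hydroxyl and an ester on the neighbouring carbon C-3″.
2. Last disconnections: removal of a methoxymethyl (MOM) ether, then the aryne annulation that makes the aryl C–O and aryl–acyl C–C bonds and closes the pyranone ring E on a para-quinol β-hydroxy ester.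
3. The para-quinol comes from oxidative dearomatisation (water enters at C-8) of the ring-A phenol of a furo[2,3-h]flavan. Its dihydrofuran ring D is closed at the aromatic stage by intramolecular Friedel–Crafts hydroxyalkylation of an α-keto ester at C-8, which avoids enolate chemistry on a base-sensitive quinone.
4. The O-7–C-2″ bond comes from SN2 opening of (2S,3R)-methyl 3-(4-methoxyphenyl)glycidate by the 7-phenoxide of a (2R)-flavan. The flavan (ring C) is built from 2,4,6-trihydroxybenzaldehyde and 4'-methoxyacetophenone by Claisen–Schmidt condensation, conjugate reduction, asymmetric transfer hydrogenation and Mitsunobu closure with inversion.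
5. Ring order: C (Mitsunobu), D (Friedel–Crafts), dearomatisation of A, then E with F attached (aryne annulation).

Key step: step 17

Remark on labels: flavan numbering is used for the chroman part (O-1, C-2 … C-8a). The dihydrofuran fused at C-7/C-8 has O-7, C-2″ (bearing 4-methoxyphenyl = anisyl) and C-3″ (quaternary carbon).
Assumption: the D-fructose-derived ketone of the Shi epoxidation is taken to give the (2S,3R)-glycidate from the trans-cinnamate, the same spatial sense as its (R,R)-epoxides from other trans-olefins. The sense would be checked against the commercial (2R,3S) enantiomer.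

**Route**

Step 1
Reactants: 1 2,4,6-trihydroxybenzaldehyde
Product: 2 2,6-dihydroxy-4-(methoxymethoxy)benzaldehyde
Conditions: MOMCl (1.0 equiv), i-Pr2NEt, THF, 0 °C
Reagents that add atoms: chloromethyl methyl ether, COCCl
Why: Williamson-type O-alkylation should occur first at the 4-hydroxyl, the only one not hydrogen-bonded to the formyl group and the most acidic.

Step 2
Reactants: 2 2,6-dihydroxy-4-(methoxymethoxy)benzaldehyde
Product: 3 2-(allyloxy)-6-hydroxy-4-(methoxymethoxy)benzaldehyde
Conditions: allyl bromide (1.05 equiv), K2CO3, acetone, rt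
Reagents that add atoms: allyl bromide, C=CCBr
Why: Williamson etherification of one of two equivalent hydroxyls; the remaining one stays chelated to the aldehyde and should resist a second alkylation.

Step 3
Reactants: 3 2-(allyloxy)-6-hydroxy-4-(methoxymethoxy)benzaldehyde; 4 4'-methoxyacetophenone
Product: 5 (E)-3-[2-(allyloxy)-6-hydroxy-4-(methoxymethoxy)phenyl]-1-(4-methoxyphenyl)prop-2-en-1-one
Conditions: KOH, EtOH, rt
Reagents that add atoms: none
Why: Claisen–Schmidt condensation (aldol addition and dehydration) should give the E-enone; allyl and MOM ethers are stable to hydroxide.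

Step 4
Reactants: 5 (E)-3-[2-(allyloxy)-6-hydroxy-4-(methoxymethoxy)phenyl]-1-(4-methoxyphenyl)prop-2-en-1-one
Product: 6 3-[2-(allyloxy)-6-hydroxy-4-(methoxymethoxy)phenyl]-1-(4-methoxyphenyl)propan-1-one
Conditions: Cu(OAc)2 (cat.), 1,2-bis(diphenylphosphino)benzene (cat.), (EtO)2MeSiH, t-BuOH, toluene, rt; aq. NH4F work-up
Reagents that add atoms: none
Why: Copper hydride conjugate reduction (Stryker-type) reduces only the enone C=C, leaving the allyl ether, the acetal and the aryl ketone, which catalytic hydrogenation would not distinguish.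

Step 5
Reactants: 6 3-[2-(allyloxy)-6-hydroxy-4-(methoxymethoxy)phenyl]-1-(4-methoxyphenyl)propan-1-one
Product: 7 (S)-3-[2-(allyloxy)-6-hydroxy-4-(methoxymethoxy)phenyl]-1-(4-methoxyphenyl)propan-1-ol
Conditions: RuCl[(S,S)-TsDPEN](p-cymene) (cat.), HCO2Na, H2O/MeOH, 40 °C
Reagents that add atoms: none
Why: Noyori–Ikariya asymmetric transfer hydrogenation; the (S,S)-catalyst should give the (S)-carbinol from an aryl alkyl ketone, and the near-neutral formate medium avoids acid-induced hemiketal dehydration.

Step 6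
Reactants: 7 (S)-3-[2-(allyloxy)-6-hydroxy-4-(methoxymethoxy)phenyl]-1-(4-methoxyphenyl)propan-1-ol
Product: 8 (2R)-5-(allyloxy)-7-(methoxymethoxy)-2-(4-methoxyphenyl)chroman
Conditions: PPh3, DIAD, toluene, 0 °C
Reagents that add atoms: none
Why: Intramolecular Mitsunobu etherification closes ring C with inversion (S carbinol to 2R flavan); the non-polar solvent and low temperature are chosen to suppress ionisation of the anisylic oxyphosphonium.

Step 7
Reactants: 8 (2R)-5-(allyloxy)-7-(methoxymethoxy)-2-(4-methoxyphenyl)chroman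
Product: 9 (2R)-5-(allyloxy)-2-(4-methoxyphenyl)chroman-7-ol
Conditions: HCl (cat.), MeOH, 40 °C
Reagents that add atoms: none
Why: Acid-catalysed transacetalisation to methanol cleaves the aryl MOM ether; the allyl ether and the flavan C-2–O bond should survive dilute acid.

Step 8
Reactants: 10 methyl (E)-4-methoxycinnamate
Product: 11 methyl (2S,3R)-3-(4-methoxyphenyl)oxirane-2-carboxylate (trans)
Conditions: D-fructose-derived diacetate ketone catalyst, KHSO5 (as 2KHSO5·KHSO4·K2SO4), NaHCO3, Bu4NHSO4, MeCN/aq. Na2EDTA, 0 °C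
Reagents that add atoms: potassium peroxymonosulfate, [K+].[O-]S(=O)(=O)OO
Why: Shi epoxidation through a chiral dioxirane and a spiro transition state; the catalyst sets both epoxide centres, and the buffered medium protects the acid-labile anisyl epoxide.

Step 9
Reactants: 9 (2R)-5-(allyloxy)-2-(4-methoxyphenyl)chroman-7-ol; 11 methyl (2S,3R)-3-(4-methoxyphenyl)oxirane-2-carboxylate
Product: 12 methyl (2S,3S)-3-{[(2R)-5-(allyloxy)-2-(4-methoxyphenyl)chroman-7-yl]oxy}-2-hydroxy-3-(4-methoxyphenyl)propanoate
Conditions: Cs2CO3 (0.5 equiv), DMF, 50 °C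
Reagents that add atoms: none
Why: SN2 epoxide opening by the phenoxide at the benzylic C-3 with inversion should give the (3S) aryl ether; basic aprotic conditions disfavour the ion-pair pathway with retention, and C-2 is oxidised in the next step so its configuration is immaterial.

Step 10
Reactants: 12 methyl (2S,3S)-3-{[(2R)-5-(allyloxy)-2-(4-methoxyphenyl)chroman-7-yl]oxy}-2-hydroxy-3-(4-methoxyphenyl)propanoate
Product: 14 methyl (2R,2″S,3″S)-5-(allyloxy)-3″-hydroxy-2,2″-bis(4-methoxyphenyl)-2″,3″-dihydrofuro[2,3-h]chroman-3″-carboxylate (3″-OH cis to the 2″-anisyl group), via α-keto ester 13 (not isolated)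
Conditions: DMP, CH2Cl2, 0 °C; filter; then MgBr2·OEt2, CH2Cl2, −40 → 0 °C; neutral work-up
Reagents that add atoms: none
Why: Dess–Martin oxidation gives the α-keto ester, and intramolecular Friedel–Crafts hydroxyalkylation (the first stage of the cyclodehydration of α-aryloxy ketones) closes ring D at C-8, the more reactive and less flanked nuclear position. In the magnesium chelate of the s-cis dicarbonyl the anisyl group eclipses the ketone oxygen and not the ester methoxyl, which should set C-3″ with OH cis to anisyl. Low temperature and absence of base guard the enolisable C-2″ centre and prevent dehydration to the benzofuran.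

Step 11
Reactants: 14 methyl (2R,2″S,3″S)-5-(allyloxy)-3″-hydroxy-2,2″-bis(4-methoxyphenyl)-2″,3″-dihydrofuro[2,3-h]chroman-3″-carboxylate
Product: 15 methyl (2R,2″S,3″S)-5-(allyloxy)-3″-(methoxymethoxy)-2,2″-bis(4-methoxyphenyl)-2″,3″-dihydrofuro[2,3-h]chroman-3″-carboxylate
Conditions: KN(SiMe3)2, THF, −78 °C; MOMCl, −78 → 0 °C
Reagents that add atoms: chloromethyl methyl ether, COCCl
Why: O-alkylation of the potassium alkoxide (Williamson) protects the hindered tertiary alcohol, which has no fragmentation path as an alkoxide and would otherwise be a second nucleophile in the aryne step.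

Step 12
Reactants: 15 methyl (2R,2″S,3″S)-5-(allyloxy)-3″-(methoxymethoxy)-2,2″-bis(4-methoxyphenyl)-2″,3″-dihydrofuro[2,3-h]chroman-3″-carboxylate
Product: 16 methyl (2R,2″S,3″S)-5-hydroxy-3″-(methoxymethoxy)-2,2″-bis(4-methoxyphenyl)-2″,3″-dihydrofuro[2,3-h]chroman-3″-carboxylate
Conditions: Pd(PPh3)4 (cat.), morpholine, THF, rt
Reagents that add atoms: none
Why: Tsuji–Trost deallylation; zerovalent palladium ionises the aryl allyl ether and morpholine traps the allyl fragment under neutral conditions that spare the MOM ether, the ester and both benzylic ethers.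

Step 13
Reactants: 16 methyl (2R,2″S,3″S)-5-hydroxy-3″-(methoxymethoxy)-2,2″-bis(4-methoxyphenyl)-2″,3″-dihydrofuro[2,3-h]chroman-3″-carboxylate
Product: 17 methyl (2R,8S,2″S,3″R)-8-hydroxy-3″-(methoxymethoxy)-2,2″-bis(4-methoxyphenyl)-5-oxo-5,8,2″,3″-tetrahydrofuro[2,3-h]chroman-3″-carboxylate (para-quinol; 8-OH cis to CO2Me; OMOM cis to the 2″-anisyl group)
Conditions: PhI(OAc)2, MeCN/H2O 3:1, 0 °C
Reagents that add atoms: water, O
Why: Hypervalent-iodine oxidative dearomatisation of a para-alkylphenol to a para-quinol. Water should enter at C-8 anti to the pseudo-axial C-3″–OMOM bond and to the anisyl group, that is syn to the pseudo-equatorial ester, which sets C-8 as required for the annulation.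

Step 14
Reactants: 18 3,5-dimethoxyphenol
Product: 19 2-bromo-3,5-dimethoxyphenol
Conditions: NBS, CH2Cl2, −78 °C → rt; chromatographic removal of the 4-bromo isomer
Reagents that add atoms: N-bromosuccinimide, O=C1CCC(=O)N1Br
Why: Electrophilic aromatic bromination ortho to the hydroxyl of the activated ring; the para isomer is separable.

Step 15
Reactants: 19 2-bromo-3,5-dimethoxyphenol
Product: 20 (2-bromo-3,5-dimethoxyphenoxy)trimethylsilane
Conditions: (Me3Si)2NH, THF, 65 °C; evaporate
Reagents that add atoms: hexamethyldisilazane, C[Si](C)(C)N[Si](C)(C)C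
Why: O-silylation of the phenol with loss of ammonia supplies the silyl group for the following O-to-C migration.

Step 16
Reactants: 20 (2-bromo-3,5-dimethoxyphenoxy)trimethylsilane
Product: 23 3,5-dimethoxy-2-(trimethylsilyl)phenyl triflate, via aryllithium 21 (not isolated), via lithium phenoxide 22 (not isolated)
Conditions: n-BuLi, THF, −78 °C; then Tf2O, −78 °C → rt
Reagents that add atoms: triflic anhydride, O=S(=O)(OS(=O)(=O)C(F)(F)F)C(F)(F)F
Why: Bromine–lithium exchange followed by anionic 1,3-silyl migration from oxygen to carbon (retro-Brook rearrangement) and O-triflation is the standard entry to 2-silylaryl triflates.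

Step 17
Reactants: 17 methyl (2R,8S,2″S,3″R)-8-hydroxy-3″-(methoxymethoxy)-2,2″-bis(4-methoxyphenyl)-5-oxo-5,8,2″,3″-tetrahydrofuro[2,3-h]chroman-3″-carboxylate; 23 3,5-dimethoxy-2-(trimethylsilyl)phenyl triflate
Product: 26 (2R,8S,2″S,3″R)-methoxymethyl ether of the target (ring E closed; 5,7-dimethoxychromanone fused at C-8/C-3″), via 3,5-dimethoxybenzyne 24 (not isolated), via aryl anion 25 (not isolated)
Conditions: KF, 18-crown-6, THF, 0 °C → rt, slow addition of 23
Reagents that add atoms: none
Why: Proposed new method: fluoride removes the silyl group of 23 and triflate leaves, giving aryne 24. The tertiary C-8 oxygen of 17 adds to the aryne carbon remote from the flanking methoxy group, so aryl anion 25 develops ortho to that methoxy group, where it is inductively stabilised; this anion attacks the ester carbonyl on C-3″ and expels methoxide. The closest known reactions are the annulation of arynes from 2-(trimethylsilyl)aryl triflates with ortho-hydroxyaryl esters to xanthones and the O-arylation of aliphatic alcohols by arynes; new here is a tertiary aliphatic β-hydroxy ester as the two-atom partner. Ring E closes by a 6-exo-trig acyl substitution, made fast by the cis 1,3-relationship of oxygen and ester carbonyl on adjacent ring-D carbons. No stereocentre is formed: the cis fusion at C-8/C-3″ is carried over from the para-quinol. The step needs the 5,7- and not the 6,8-dimethoxy pattern (secured by the methoxy group beside the triple bond), a single oxygen nucleophile (secured by the MOM ether), and capture of 25 before protonation or retro-aldol cleavage of the alkoxide (hence an aprotic solvent without acidic C–H bonds, low temperature and slow aryne release).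

Step 18
Reactants: 26 (2R,8S,2″S,3″R)-methoxymethyl ether of the target
Product: 27 CNP0251458.1, the (2R,8S,2″S,3″R)-3″-hydroxy compound
Conditions: MgBr2·OEt2, EtSH, Et2O/CH2Cl2, 0 °C → rt
Reagents that add atoms: none
Why: Chelation of magnesium between the ketone and the α-MOM ether activates this acetal for transfer of the methoxymethyl group to the thiol. The doubly β-alkoxy-substituted dienone is a poor thiol acceptor, and the mild Lewis acid should leave the anisylic C–O bonds intact.

**Compound list**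

1 | 2,4,6-trihydroxybenzaldehyde | O=Cc1c(O)cc(O)cc1O | starting material
2 | 2,6-dihydroxy-4-(methoxymethoxy)benzaldehyde | O=Cc1c(O)cc(OCOC)cc1O | intermediate
3 | 2-(allyloxy)-6-hydroxy-4-(methoxymethoxy)benzaldehyde | O=Cc1c(O)cc(OCOC)cc1OCC=C | intermediate
4 | 4'-methoxyacetophenone | CC(=O)c1ccc(OC)cc1 | starting material
5 | (E)-3-[2-(allyloxy)-6-hydroxy-4-(methoxymethoxy)phenyl]-1-(4-methoxyphenyl)prop-2-en-1-one | COc1ccc(cc1)C(=O)/C=C/c1c(O)cc(OCOC)cc1OCC=C | intermediate
6 | 3-[2-(allyloxy)-6-hydroxy-4-(methoxymethoxy)phenyl]-1-(4-methoxyphenyl)propan-1-one | COc1ccc(cc1)C(=O)CCc1c(O)cc(OCOC)cc1OCC=C | intermediate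
7 | (S)-3-[2-(allyloxy)-6-hydroxy-4-(methoxymethoxy)phenyl]-1-(4-methoxyphenyl)propan-1-ol | COc1ccc(cc1)[C@@H](O)CCc1c(O)cc(OCOC)cc1OCC=C | intermediate
8 | (2R)-5-(allyloxy)-7-(methoxymethoxy)-2-(4-methoxyphenyl)chroman | COc1ccc([C@H]2CCc3c(OCC=C)cc(OCOC)cc3O2)cc1 | intermediate
9 | (2R)-5-(allyloxy)-2-(4-methoxyphenyl)chroman-7-ol | COc1ccc([C@H]2CCc3c(OCC=C)cc(O)cc3O2)cc1 | intermediate
10 | methyl (E)-4-methoxycinnamate | COC(=O)/C=C/c1ccc(OC)cc1 | starting material
11 | methyl (2S,3R)-3-(4-methoxyphenyl)oxirane-2-carboxylate | COC(=O)[C@H]1O[C@@H]1c1ccc(OC)cc1 | intermediate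
12 | methyl (2S,3S)-3-{[(2R)-5-(allyloxy)-2-(4-methoxyphenyl)chroman-7-yl]oxy}-2-hydroxy-3-(4-methoxyphenyl)propanoate | COC(=O)[C@@H](O)[C@H](c1ccc(OC)cc1)Oc1cc(OCC=C)c2CC[C@H](c3ccc(OC)cc3)Oc2c1 | intermediate
13 | methyl (3S)-3-{[(2R)-5-(allyloxy)-2-(4-methoxyphenyl)chroman-7-yl]oxy}-3-(4-methoxyphenyl)-2-oxopropanoate (α-keto ester) | COC(=O)C(=O)[C@H](c1ccc(OC)cc1)Oc1cc(OCC=C)c2CC[C@H](c3ccc(OC)cc3)Oc2c1 | intermediate (not isolated)
14 | methyl (2R,2″S,3″S)-5-(allyloxy)-3″-hydroxy-2,2″-bis(4-methoxyphenyl)-2″,3″-dihydrofuro[2,3-h]chroman-3″-carboxylate | COc1ccc([C@H]2CCc3c(O2)c2c(O[C@@H](c4ccc(OC)cc4)[C@]2(O)C(=O)OC)cc3OCC=C)cc1 | intermediate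
15 | methyl (2R,2″S,3″S)-5-(allyloxy)-3″-(methoxymethoxy)-2,2″-bis(4-methoxyphenyl)-2″,3″-dihydrofuro[2,3-h]chroman-3″-carboxylate | COc1ccc([C@H]2CCc3c(O2)c2c(O[C@@H](c4ccc(OC)cc4)[C@]2(OCOC)C(=O)OC)cc3OCC=C)cc1 | intermediate
16 | methyl (2R,2″S,3″S)-5-hydroxy-3″-(methoxymethoxy)-2,2″-bis(4-methoxyphenyl)-2″,3″-dihydrofuro[2,3-h]chroman-3″-carboxylate | COc1ccc([C@H]2CCc3c(O2)c2c(O[C@@H](c4ccc(OC)cc4)[C@]2(OCOC)C(=O)OC)cc3O)cc1 | intermediate
17 | methyl (2R,8S,2″S,3″R)-8-hydroxy-3″-(methoxymethoxy)-2,2″-bis(4-methoxyphenyl)-5-oxo-5,8,2″,3″-tetrahydrofuro[2,3-h]chroman-3″-carboxylate (key-step precursor) | COc1ccc([C@H]2CCC3=C(O2)[C@]2(O)[C@@](OCOC)(C(=O)OC)[C@H](c4ccc(OC)cc4)OC2=CC3=O)cc1 | intermediate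
18 | 3,5-dimethoxyphenol | COc1cc(O)cc(OC)c1 | starting material
19 | 2-bromo-3,5-dimethoxyphenol | COc1cc(O)c(Br)c(OC)c1 | intermediate
20 | (2-bromo-3,5-dimethoxyphenoxy)trimethylsilane | COc1cc(O[Si](C)(C)C)c(Br)c(OC)c1 | intermediate
21 | (2-lithio-3,5-dimethoxyphenoxy)trimethylsilane (aryllithium) | COc1cc(O[Si](C)(C)C)c([Li])c(OC)c1 | intermediate (not isolated)
22 | lithium 3,5-dimethoxy-2-(trimethylsilyl)phenoxide | COc1cc([O-])c([Si](C)(C)C)c(OC)c1.[Li+] | intermediate (not isolated)
23 | 3,5-dimethoxy-2-(trimethylsilyl)phenyl triflate | COc1cc(OC)c([Si](C)(C)C)c(OS(=O)(=O)C(F)(F)F)c1 | intermediate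
24 | 3,5-dimethoxybenzyne | COC1=CC(OC)=CC#C1 | intermediate (not isolated)
25 | potassium salt of the 8-O-(3,5-dimethoxyphenyl) ether of 17, carbanion at the ring carbon ortho to both O-8 and OMe (aryl anion) | COc1ccc([C@H]2CCC3=C(O2)[C@]2(Oc4cc(OC)cc(OC)[c-]4)[C@@](OCOC)(C(=O)OC)[C@H](c4ccc(OC)cc4)OC2=CC3=O)cc1.[K+] | intermediate (not isolated)
26 | (2R,8S,2″S,3″R)-methoxymethyl ether of the target (key-step product) | COc1ccc([C@H]2CCC3=C(O2)[C@]24Oc5cc(OC)cc(OC)c5C(=O)[C@@]2(OCOC)[C@H](c2ccc(OC)cc2)OC4=CC3=O)cc1 | intermediate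
27 | CNP0251458.1, (2R,8S,2″S,3″R) | COc1ccc([C@H]2CCC3=C(O2)[C@]24Oc5cc(OC)cc(OC)c5C(=O)[C@@]2(O)[C@H](c2ccc(OC)cc2)OC4=CC3=O)cc1 | target

**Step count**

Total step count: 18.
Longest linear sequence: 14 steps (steps 1–7, 9–13, 17, 18).

**Steps most likely to fail**

1. Step 17 (aryne annulation). The C-8 alkoxide may fragment by retro-aldol cleavage of the C-8–C-3″ bond before it is arylated. O-arylation of the hindered tertiary oxygen may be slow against self-consumption of the aryne. The aryl anion may be protonated before it reaches the ester, leaving an open aryl ether.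
   Fallback, by known oxidative phenol C–O coupling; it sets out from 15 and comes back at 26. Ester 15 is reduced with i-Bu2AlH (CH2Cl2, −78 °C) to the aldehyde F1. Bromophenol 19 is allylated (allyl bromide, K2CO3) to 1-(allyloxy)-2-bromo-3,5-dimethoxybenzene F2, which n-BuLi converts at −78 °C into 2-(allyloxy)-4,6-dimethoxyphenyllithium F3. Addition of F3 to F1 gives the diaryl carbinol F4 (both epimers at the new carbinol carbon are usable), and Dess–Martin oxidation gives the aryl ketone F5. Pd(PPh3)4 and morpholine remove both allyl groups to give the bis-phenol F6. PhI(OAc)2 in (CF3)2CHOH then oxidises the ring-A phenol while the hydroxyl ortho to the ketone closes ring E on C-8, necessarily from the face that carries the acyl group, to give 26.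

2. Step 13 (dearomatisation). Water may add to the wrong face of C-8 or to C-6, or the C-3″ substituent may be lost from C-8 with formation of a quinone.
   Fallback with stereospecific oxygen placement; it sets out from 14 and comes back at 17. Carbinol 14 is deallylated (Pd(PPh3)4, morpholine) to the phenol with free tertiary hydroxyl F7. PhI(OAc)2 in dry MeCN, with that hydroxyl as the internal nucleophile, should give the spiro-epoxy dienone F8, whose epoxide oxygen is held on the anisyl face. Acetic acid with NaOAc opens the epoxide at C-8 with inversion to the 8-acetate F9, so the C-8 oxygen ends cis to the ester. The tertiary alcohol is protected (MOMCl, i-Pr2NEt, Bu4NI) to give F10, and K2CO3 in MeOH removes the acetate to give 17.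

3. Step 10 (oxidation and ring-D closure). The α-keto ester may enolise and lose configuration at C-2″, the ring may close at C-6 instead of C-8, or the carbinol may dehydrate to the aromatic benzofuran.
   Fallback that forms ring D after oxidation of ring A; it sets out from 12 and comes back at 17. Hydroxy ester 12 is protected as the MOM ether F11 (MOMCl, i-Pr2NEt) and deallylated (Pd(PPh3)4, morpholine) to the phenol F12. Teuber oxidation with (KSO3)2NO gives the 5,8-quinone F13. LiN(SiMe3)2 in THF at −78 °C then forms the ester enolate, which adds to the C-8 carbonyl in a 5-exo aldol reaction through a lithium-bridged chelate that places OH cis to CO2Me and the anisyl group on the convex face, to give 17. This path needs no α-keto ester, at the price of enolate chemistry on a base-sensitive quinone (β-elimination of the C-7 oxygen and deprotonation at C-4 are its own hazards).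

**Further compounds**

F1 | step 17 | (2R,2″S,3″S)-5-(allyloxy)-3″-(methoxymethoxy)-2,2″-bis(4-methoxyphenyl)-2″,3″-dihydrofuro[2,3-h]chroman-3″-carbaldehyde | COc1ccc([C@H]2CCc3c(O2)c2c(O[C@@H](c4ccc(OC)cc4)[C@]2(OCOC)C=O)cc3OCC=C)cc1
F2 | step 17 | 1-(allyloxy)-2-bromo-3,5-dimethoxybenzene | COc1cc(OCC=C)c(Br)c(OC)c1
F3 | step 17 | 2-(allyloxy)-4,6-dimethoxyphenyllithium | [Li]c1c(OCC=C)cc(OC)cc1OC
F4 | step 17 | [2-(allyloxy)-4,6-dimethoxyphenyl] carbinol from F1 (epimer mixture at the carbinol carbon) | COc1ccc([C@H]2CCc3c(O2)c2c(O[C@@H](c4ccc(OC)cc4)[C@]2(OCOC)C(O)c2c(OCC=C)cc(OC)cc2OC)cc3OCC=C)cc1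
F5 | step 17 | 3″-[2-(allyloxy)-4,6-dimethoxybenzoyl] ketone | COc1ccc([C@H]2CCc3c(O2)c2c(O[C@@H](c4ccc(OC)cc4)[C@]2(OCOC)C(=O)c2c(OCC=C)cc(OC)cc2OC)cc3OCC=C)cc1
F6 | step 17 | 5-hydroxy-3″-(2-hydroxy-4,6-dimethoxybenzoyl) bis-phenol | COc1ccc([C@H]2CCc3c(O2)c2c(O[C@@H](c4ccc(OC)cc4)[C@]2(OCOC)C(=O)c2c(O)cc(OC)cc2OC)cc3O)cc1
F7 | step 13 | methyl (2R,2″S,3″S)-5,3″-dihydroxy-2,2″-bis(4-methoxyphenyl)-2″,3″-dihydrofuro[2,3-h]chroman-3″-carboxylate | COc1ccc([C@H]2CCc3c(O2)c2c(O[C@@H](c4ccc(OC)cc4)[C@]2(O)C(=O)OC)cc3O)cc1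
F8 | step 13 | spiro-epoxy dienone (C-8–O–C-3″ epoxide on the anisyl face) | COc1ccc([C@H]2CCC3=C(O2)[C@]24O[C@]4(C(=O)OC)[C@H](c4ccc(OC)cc4)OC2=CC3=O)cc1
F9 | step 13 | 8-acetoxy-3″-hydroxy para-quinol ester (8-OAc cis to CO2Me) | COc1ccc([C@H]2CCC3=C(O2)[C@]2(OC(C)=O)[C@@](O)(C(=O)OC)[C@H](c4ccc(OC)cc4)OC2=CC3=O)cc1
F10 | step 13 | 8-acetoxy-3″-(methoxymethoxy) para-quinol ester | COc1ccc([C@H]2CCC3=C(O2)[C@]2(OC(C)=O)[C@@](OCOC)(C(=O)OC)[C@H](c4ccc(OC)cc4)OC2=CC3=O)cc1
F11 | step 10 | methyl (2S,3S)-3-{[(2R)-5-(allyloxy)-2-(4-methoxyphenyl)chroman-7-yl]oxy}-2-(methoxymethoxy)-3-(4-methoxyphenyl)propanoate | COC(=O)[C@@H](OCOC)[C@H](c1ccc(OC)cc1)Oc1cc(OCC=C)c2CC[C@H](c3ccc(OC)cc3)Oc2c1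
F12 | step 10 | methyl (2S,3S)-3-{[(2R)-5-hydroxy-2-(4-methoxyphenyl)chroman-7-yl]oxy}-2-(methoxymethoxy)-3-(4-methoxyphenyl)propanoate | COC(=O)[C@@H](OCOC)[C@H](c1ccc(OC)cc1)Oc1cc(O)c2CC[C@H](c3ccc(OC)cc3)Oc2c1
F13 | step 10 | (2R)-flavan-5,8-quinone 7-O-ether of the MOM-protected hydroxy ester | COC(=O)[C@@H](OCOC)[C@H](c1ccc(OC)cc1)OC1=CC(=O)C2=C(O[C@@H](c3ccc(OC)cc3)CC2)C1=O
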